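Substrate in Monday's flask stands at 27.0% of its charge from 10.0 h on, while Thursday's flask, at 10 °C, runs down to 1.7%. Here that plateau is read as free catalyst ceasing to work, not as equilibrium.

| flask | substrate | reagent | free catalyst | temperature | remark | time |
|---|---|---|---|---|---|---|
| Monday's | 0.050 M | 0.10 M | 0.10 mM | 25 °C | the very flask that is asked about, followed so far |  |
| Thursday's | 0.034 M | 0.10 M | 0.10 mM | 10 °C | run made earlier |  |
| flask | 0.050 M | 0.100 M | 0.10 mM | 25 °C |  | 40 h |

| run | time / h | target / % | substrate / % |
|---|---|---|---|
| Monday's | 5.00 | 67.5 | 31.9 |
| Monday's | 10.0 | 73.7 | 27.0 |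
| Monday's | 15.0 | 73.5 | 26.9 |
| Monday's | 20.0 | 73.3 | 27.0 |
| Monday's | 25.0 | 73.4 | 26.9 |
| Thursday's | 1.33 | 32.7 | 66.7 |
| Thursday's | 4.00 | 70.3 | 28.2 |
| Thursday's | 8.00 | 91.9 | 8.0 |
| Thursday's | 12.0 | 97.2 | 2.6 |
| Thursday's | 15.0 | 98.8 | 1.7 |

(each reading ± 0.5 percentage points)

- north: at 40 h raise the temperature by 25 K, then wait 40 h
- south: change nothing and wait 40 h more
- north-west: at 40 h add reagent, 50.0% of the amount charged, then wait 40 h
- south-east: at 40 h take out 90% of the target then present, then wait 40 h
- east: at 40 h add free catalyst, 50.0% of the amount charged, then wait 40 h

- what is taken out of target is counted as made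
- additions bring no volume worth counting

* target, in percent of the substrate first charged, at 40 h
* which option adds most target ("none" when 2 percentage points or less is all one gets) (north / south / north-west / south-east / east / none)
* target present, with what was taken out counted in, in percent of the substrate first charged, after north
* target present, with what was taken out counted in, in percent of the substrate first charged, after north-west

**The budget.** One number then describes Monday's flask: the catalyst budget, the natural logarithm of charged over plateau substrate. It is the logarithmic distance that one charge of free catalyst carries the substrate, here 1.31. By 5.00 h Monday's flask had used 87.1% of it.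

**What matters.** The rate constant need not be known, since the plateau gives the budget directly. The time need not be known well: target readings from 10.0 h to 25.0 h span 0.4 percentage points against a scatter of 0.5 points. The reagent charge of Monday's flask is already inside its plateau reading, so the budget needs no separate reagent term. One-to-one use leaves Monday's flask 63.3% of its reagent charge, so reagent has not run out at the plateau. The plateau itself must be good, and neighbouring readings there shift the budget by 0.00371.

**The reckoning.** Target at 40 h is the plateau, 73.5%. Heat, reagent, waiting and removal of target each leave it there. East brings a budget of 0.656, taking substrate to 14.0%, a gain of 13 points.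

**The forecast.** It gives 73.5% (72.9% to 74.1%), 73.5% after north, 73.5% after north-west and east as best: “The catalyst is therefore dead by 40 h”.

**The result.** The flask gives 73.3%, with 73.3% after north, 73.3% after north-west, and east as best. At 20.0 h free catalyst stands at 0.0177% of its charge and spent catalyst at >99.9%. East adds 15 points, where the budget gave 13 points.

    substrate + reagent + free catalyst → target + free catalyst, rate k1*[substrate]*[reagent]*[free catalyst]/(1 + ([substrate]/sat1)) (17.0 mM, k = 53.0 /M²/s, Ea = 36.0 kJ/mol)
    free catalyst → spent catalyst (k = 1.20 × 10⁻⁴ /s, Ea = 85.0 kJ/mol)
    (constants at 25 °C)

**A second flask.** The neighbour with 4.0 × 10⁻⁴ M of free catalyst has a budget of 5.24, which leaves 0.528% substrate. It gives 99.9% target and 0.056% substrate.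

The runs are calculated for an exercise, noise included.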